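## Structural features

The target is an achiral flavone: a benzo ring A fused through C4a–C8a to a 4-pyranone ring C, with a 4-hydroxyphenyl ring B on C2. It has no stereocentre, so no stereochemical relationship has to be set. Every carbon of ring A is substituted: C5, C6, C7 and C8 carry OMe, OMe, OH and OMe, and C3 of ring C carries a fifth methoxy group. The fragile points are the two free phenols (7-OH and 4′-OH), the hexasubstituted ring A, which is electron-rich enough to oxidise to a quinone, the 5-OMe peri to the carbonyl (lost with Lewis acids), and the pyranone, which opens when strong nucleophiles attack C2. The real difficulty is the oxygen pattern rather than the skeleton: of four contiguous ring A oxygens only O7 must stay unmethylated, and the ring has no free CH to guide a late correction. The key step uses the fact that C5–C8 are four adjacent oxygen-bearing carbons, the pattern of a squaric ester, sitting on the C4a–C8a double bond of a 4-pyranone, so ring A can be closed last at C8–C8a with each oxygen arriving in a different state.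

## Logic of the disconnections

19 from 18: the two O–C(tert-butyl) bonds at O7 and O4′ are cut. Both phenols are masked by the same acid-labile group, so one closing step frees them and all earlier chemistry runs on fully etherified material. The forward step must be an acidolysis that leaves five methyl ethers alone; ring A of 18 has no free position for C-alkylation.

18 from 17: the O8–CH3 bond is cut. The C8 oxygen is the only one that leaves the ring-forming step as a free phenol, so it can be methylated without any selectivity question. The forward step needs a base that the tert-butyl ethers tolerate.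

17 from 14 (through 15 and 16): the C8–C8a bond is cut and ring A is folded back into a four-membered ring. This removes the whole benzo ring and traces its four oxygens to one C4 unit: carbinol carbon to C5, enol-ether carbon to C6, α-carbon to C7, carbonyl carbon to C8. The forward step must open the cyclobutenone thermally with the pyranonyl group turning inward, close onto the pyranone CH next to the ring oxygen, and spare the tert-butyl ethers.

14 from 13: the O–CH3 bond at the carbinol carbon is cut. Capping this oxygen as its methyl ether fixes the 5-OMe before the ring expansion and keeps the product at the phenol rather than the quinone level. The forward step must methylate a tertiary alcohol without making its alkoxide.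

13 from 6 and 10 (through 11 and 12): the C–C bond between pyranone C5 and the carbinol carbon is cut. This is the convergent cut into two halves of similar size. The forward step needs a nucleophilic pyranone C5 and attack on the carbonyl of 10 that lies next to the methoxy-bearing carbon.

10 from 9, and 9 from 7 (through 8): first the O–C(tert-butyl) bond, then one O–CH3 bond of symmetric 7 are cut. In this way 10 arises from commercial 7 by a single hydrolysis and one alkylation. The forward steps must stop the hydrolysis at the mono-anion and alkylate a weakly nucleophilic anion with a tertiary electrophile.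

6 from 5: the C5–I bond is cut. The halogen of 6 is the handle for fast halogen–metal exchange at the carbon that direct deprotonation would not reach. The forward step must iodinate the pyranone α-carbon in preference to ring B and without acid.

5 from 3 and 4: the C2–C1′ bond between rings C and B is cut. Ring B arrives complete with its protected oxygen in a cross-coupling. The forward step needs mild base because of the pyranone.

3 from 2, and 2 from 1: the O3–CH3 bond and the C2–I bond are cut, leading back to commercial 1. The forward steps rely on the enolic hydroxyl directing the halogen to the neighbouring C2 and then being methylated.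

## Other disconnections considered

Alternative 1: The cut is at the C6–O and C8–O bonds only; no skeletal bond and no ring is formed. In the forward direction kaempferol A3 would be benzylated at O7 and O4′, methylated at O3 and O5, and brominated to the 6,8-dibromide A2. NaOMe with CuBr would then replace both bromines to give A1, and hydrogenolysis would finish.
- In its favour: the whole carbon skeleton is bought, and the route is about five steps. On step economy it is clearly better than the chosen plan. The differentiation of O7 rests on the known acidity order of the flavonol hydroxyls, which is at least the equal of steric control in a squarate addition.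
- Against it: the partial alkylations of A3 give mixtures, and the chelated 5-OH needs forcing methylation. The key step asks for two CuBr-mediated substitutions, each at a carbon flanked by two ortho oxygens, in hot methoxide. Hydrodebromination at either position would compete, and its outcome would be hard to separate from A1; methoxide can also attack C2 of the pyranone.
- Comparison: mechanistically it is a plain CuBr-mediated aromatic substitution and is structurally undemanding, but both substitutions must go to completion on a base-sensitive substrate. The chosen plan is longer but places each oxygen constructively.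

Alternative 2: The cut is through ring C at O1–C8a, C4–C4a and O1–C2, with ring A as a symmetric aryne. In the forward direction CsF would release the aryne from A5. The carboxylate oxygen of A6 adds, the aryl anion takes the acyl carbon, and the phenoxide closes 6-endo onto the ynone to give A4.
- In its favour: it is convergent, ring C forms in one operation, and the symmetry of the aryne removes any regiochemical question in the insertion. On convergency it is the equal or the better of the chosen plan.
- Against it: A4 has hydrogen at C3, so C3 oxygenation and methylation cost two more steps. A4 also has identical benzyl ethers at O6 and O7; after hydrogenolysis the more acidic 7-OH would react first, so a protect–methylate–deprotect detour is needed to methylate O6. A5 is a hexasubstituted arene whose preparation is long, so the ring A oxygen problem is moved rather than solved. Closure in the 5-exo mode, towards the aurone skeleton, is a possible leak.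
- Comparison: neither plan has a stereochemical issue. The chosen plan is better on the differentiation of O7 and on carrying the C3 oxygen from the start.

Alternative 3: The cut is at O1–C2 of ring C, with the C3–O bond made afterwards. In the forward direction the arene A9, which has one free CH para to the benzyloxy group, would be acylated to the ynone A8. ICl would activate the alkyne, an ortho methoxy oxygen would close 6-endo-dig, and chloride would remove the methyl group to give A7. Methoxylation of the C3 iodide with NaOMe and CuI, and hydrogenolysis, would follow.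
- In its favour: the two ortho methoxy groups of A8 are equivalent, and O7 is unique by symmetry from the first step. That is a cleaner differentiation than the steric control of the chosen plan and is named here as the better solution on that point. The iodocyclisation is closely precedented for ortho-methoxyaryl ynones, so on predictability of the ring-forming step it is also the better. The step count would be comparable once A9 is in hand.
- Against it: A9 itself needs several steps. ICl is an electrophile and oxidant towards very electron-rich rings. The late methoxylation of an α-iodo enone puts methoxide and CuI on a base-sensitive flavone, with reduction of the C–I bond as a competitor.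
- Comparison: the chosen plan brings the 3-OMe in from the start and builds ring A from an inexpensive C4 unit, at the price of an untested ring-expansion partner.

Key step: step 9

Remark on the chemistry: the 4′-oxygen is carried as a tert-butyl ether (not a benzyl ether) so that one acid step frees both phenols; the precursor and product of the key step keep their skeletons.
Remark on the chemistry: ring expansion of a furyl carbinol stops at a 6-hydroxy-2H-pyran-3(6H)-one, two hydrogens richer than a 3-hydroxy-4-pyranone, and the extra oxidant and hot acid would endanger an electron-rich benzylic carbinol; the aryl pyranone is therefore made by cross-coupling on commercial pyromeconic acid.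
Remark on the chemistry: in the running text the pyranone is numbered as in 5 (aryl at C2, linking carbon C5, free CH C6); as a substituent the same ring is named 6-aryl-5-methoxy-4-oxo-4H-pyran-3-yl.

## Route

Step 1
Reactants: 1 3-hydroxy-4H-pyran-4-one (pyromeconic acid)
Product: 2 3-hydroxy-2-iodo-4H-pyran-4-one
Conditions: I2 (1.0 equiv), Na2CO3, H2O, 0 °C to rt; then acidify to pH 3
Reagents that add atoms: iodine, II
Why: Electrophilic iodination of the pyranone enolate; deprotonation of the 3-hydroxyl makes C2 the β-carbon of an enolate (O3–C3=C2), the position where 3-hydroxy-4-pyranones take up electrophiles (aldol, Mannich, halogenation), so one equivalent of iodine should give the 2-iodide and leave C5 and C6 alone.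

Step 2
Reactants: 2 3-hydroxy-2-iodo-4H-pyran-4-one
Product: 3 2-iodo-3-methoxy-4H-pyran-4-one
Conditions: MeI, K2CO3, acetone, 45 °C
Reagents that add atoms: iodomethane, CI
Why: Williamson O-methylation of the acidic enolic hydroxyl with a weak, non-nucleophilic base; carbonate in acetone should not displace the vinylogous acyl iodide at C2.

Step 3
Reactants: 3 2-iodo-3-methoxy-4H-pyran-4-one; 4 (4-tert-butoxyphenyl)boronic acid
Product: 5 2-(4-tert-butoxyphenyl)-3-methoxy-4H-pyran-4-one
Conditions: Pd(PPh3)4 (5 mol %), K2CO3, 1,4-dioxane/H2O 5:1, 70 °C
Reagents that add atoms: none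
Why: Suzuki–Miyaura coupling; the C2–I bond is a vinylogous acyl iodide that adds readily to zerovalent palladium, the aryl tert-butyl ether is inert to aqueous carbonate, and the mild base and moderate temperature spare the pyranone ring.

Step 4
Reactants: 5 2-(4-tert-butoxyphenyl)-3-methoxy-4H-pyran-4-one
Product: 6 2-(4-tert-butoxyphenyl)-5-iodo-3-methoxy-4H-pyran-4-one
Conditions: ICl (1.1 equiv), pyridine (2.5 equiv), CH2Cl2, 0 °C to rt
Reagents that add atoms: iodine monochloride, ClI
Why: Electrophilic α-iodination of a β-alkoxy enone (vinylogous ester): iodonium adds to C5, the β-carbon of the enol ether O1–C6=C5, and pyridine removes the C5 proton from the oxocarbenium ion; pyridine keeps the medium non-acidic for the tert-butyl ether, whose bulk, together with the electron-poor pyranone on ring B, should disfavour iodination of ring B.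

Step 5
Reactants: 7 dimethyl squarate
Product: 9 silver 2-methoxy-3,4-dioxocyclobut-1-en-1-olate, via sodium salt of the monomethyl ester 8 (not isolated)
Conditions: NaOH (1.0 equiv), MeOH/H2O, 0 °C; then AgNO3 (1.0 equiv), H2O, rt, dark; filter, dry
Reagents that add atoms: sodium hydroxide, [Na+].[OH-]; silver nitrate, [Ag+].[O-][N+](=O)[O-]
Why: Addition–elimination of hydroxide at one vinylogous ester carbon should stop after one methoxy group because the product is an anion; AgNO3 then precipitates the silver salt by metathesis.

Step 6
Reactants: 9 silver 2-methoxy-3,4-dioxocyclobut-1-en-1-olate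
Product: 10 3-tert-butoxy-4-methoxycyclobut-3-ene-1,2-dione
Conditions: tBuCl (5 equiv), Et2O, rt, dark
Reagents that add atoms: tert-butyl chloride, CC(C)(C)Cl
Why: Silver-assisted SN1 O-alkylation of the vinylogous carboxylate by the tert-butyl cation, the classical silver-salt route to hindered squarate esters; alkylation at either oxygen of the delocalised anion gives the same 1,2-dione.

Step 7
Reactants: 6 2-(4-tert-butoxyphenyl)-5-iodo-3-methoxy-4H-pyran-4-one; 10 3-tert-butoxy-4-methoxycyclobut-3-ene-1,2-dione
Product: 13 racemic 2-tert-butoxy-4-[6-(4-tert-butoxyphenyl)-5-methoxy-4-oxo-4H-pyran-3-yl]-4-hydroxy-3-methoxycyclobut-2-en-1-one, via pyranonylmagnesium chloride 11 (not isolated), via chloromagnesium alkoxide of the adduct 12 (not isolated)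
Conditions: iPrMgCl·LiCl (1.05 equiv), THF, −40 °C, 30 min; then cannulate into 10 (1.2 equiv), THF, −78 °C; aq. NH4Cl
Reagents that add atoms: none
Why: Iodine–magnesium exchange on an α-iodo enone, then 1,2-addition of the alkenyl Grignard reagent to a squarate carbonyl; low temperature should keep the magnesiated β-alkoxy enone from opening by β-elimination, and the tert-butoxy group shields the carbonyl beside it, so attack should go to C1 (next to the methoxy-bearing carbon) and place OtBu on the α-carbon of the cyclobutenone; the new quaternary carbinol centre forms as a racemate and is erased in step 9.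

Step 8
Reactants: 13 racemic 2-tert-butoxy-4-[6-(4-tert-butoxyphenyl)-5-methoxy-4-oxo-4H-pyran-3-yl]-4-hydroxy-3-methoxycyclobut-2-en-1-one
Product: 14 racemic 2-tert-butoxy-4-[6-(4-tert-butoxyphenyl)-5-methoxy-4-oxo-4H-pyran-3-yl]-3,4-dimethoxycyclobut-2-en-1-one
Conditions: MeI (excess), Ag2O, MeCN, 4 Å sieves, rt, dark
Reagents that add atoms: iodomethane, CI
Why: Purdie methylation of the tertiary cyclobutenol under neutral conditions, the usual way to cap squarate adducts; it avoids alkoxide-triggered ring opening and leaves both tert-butyl ethers intact.

Step 9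
Reactants: 14 racemic 2-tert-butoxy-4-[6-(4-tert-butoxyphenyl)-5-methoxy-4-oxo-4H-pyran-3-yl]-3,4-dimethoxycyclobut-2-en-1-one
Product: 17 7-tert-butoxy-2-(4-tert-butoxyphenyl)-8-hydroxy-3,5,6-trimethoxy-4H-chromen-4-one, via (3Z)-dienylketene 15 (not isolated), via 8aH-chromene-4,8-dione tautomer 16 (not isolated)
Conditions: toluene (degassed, dilute), 110 °C, argon, base-washed glassware
Reagents that add atoms: none
Why: Moore rearrangement: heat opens the C1–C4 bond of the cyclobutenone in a conrotatory four-electron electrocyclic reaction to the dienylketene 15. The C4 methoxy donor turns outward, so the pyranonyl group turns inward and ends cis to the ketene-bearing carbon, the only geometry that can close. A thermal disrotatory six-electron electrocyclisation then joins the ketene carbon to pyranone C6 (the CH next to the ring oxygen), forming C8–C8a and closing ring A as a six-membered carbocycle to give dienone 16. Enolisation of 16 moves the 8a hydrogen to O8 and gives the aromatic phenol 17; no stereocentre remains, because the carbinol centre of 14 and the 8a centre of 16 both become sp2. The closest known reactions are the ring expansions of 4-aryl-, 4-heteroaryl- and 4-alkenyl-4-alkoxycyclobutenones from squarates to para-alkoxyphenols, with the pyranone C5=C6 bond taking the part of the alkenyl π bond. Site selectivity is secured by the substrate, since the linking carbon has only one CH neighbour (the other is the C4 carbonyl carbon), and the oxygens fall as carbinol carbon to C5 (OMe), enol-ether carbon to C6 (OMe), α-carbon to C7 (OtBu), ketene carbon to C8 (OH). The tert-butyl ethers are expected to survive 110 °C in the absence of acid, and degassing protects the electron-rich para-methoxyphenol from autoxidation.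

Step 10
Reactants: 17 7-tert-butoxy-2-(4-tert-butoxyphenyl)-8-hydroxy-3,5,6-trimethoxy-4H-chromen-4-one
Product: 18 7-tert-butoxy-2-(4-tert-butoxyphenyl)-3,5,6,8-tetramethoxy-4H-chromen-4-one
Conditions: MeI, K2CO3, acetone, 50 °C
Reagents that add atoms: iodomethane, CI
Why: Williamson methylation of the C8 phenol, the only acidic OH present and not hydrogen-bonded to the C4 carbonyl; tert-butyl ethers are stable to K2CO3.

Step 11
Reactants: 18 7-tert-butoxy-2-(4-tert-butoxyphenyl)-3,5,6,8-tetramethoxy-4H-chromen-4-one
Product: 19 7-hydroxy-2-(4-hydroxyphenyl)-3,5,6,8-tetramethoxy-4H-chromen-4-one (CNP0539397.0)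
Conditions: TFA/CH2Cl2 1:4, 0 °C to rt
Reagents that add atoms: none
Why: Acidolysis (E1) of both aryl tert-butyl ethers should release O7 and O4′ as phenols with loss of isobutene; methyl ethers and the flavone are inert to TFA at room temperature, ring A has no free position for tert-butylation, and ring B is deactivated by its conjugation with the pyranone carbonyl.

## Compound list

1 | 3-hydroxy-4H-pyran-4-one (pyromeconic acid) | O=c1ccocc1O | starting material
2 | 3-hydroxy-2-iodo-4H-pyran-4-one | O=c1ccoc(I)c1O | intermediate
3 | 2-iodo-3-methoxy-4H-pyran-4-one | COc1c(I)occc1=O | intermediate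
4 | (4-tert-butoxyphenyl)boronic acid | CC(C)(C)Oc1ccc(B(O)O)cc1 | starting material
5 | 2-(4-tert-butoxyphenyl)-3-methoxy-4H-pyran-4-one | COc1c(-c2ccc(OC(C)(C)C)cc2)occc1=O | intermediate
6 | 2-(4-tert-butoxyphenyl)-5-iodo-3-methoxy-4H-pyran-4-one | COc1c(-c2ccc(OC(C)(C)C)cc2)occ(I)c1=O | intermediate
7 | dimethyl squarate (3,4-dimethoxycyclobut-3-ene-1,2-dione) | COC1=C(OC)C(=O)C1=O | starting material
8 | sodium 2-methoxy-3,4-dioxocyclobut-1-en-1-olate | COC1=C([O-])C(=O)C1=O.[Na+] | intermediate
9 | silver 2-methoxy-3,4-dioxocyclobut-1-en-1-olate | COC1=C([O-])C(=O)C1=O.[Ag+] | intermediate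
10 | 3-tert-butoxy-4-methoxycyclobut-3-ene-1,2-dione | COC1=C(OC(C)(C)C)C(=O)C1=O | intermediate
11 | [6-(4-tert-butoxyphenyl)-5-methoxy-4-oxo-4H-pyran-3-yl]magnesium chloride (LiCl complex) | COc1c(-c2ccc(OC(C)(C)C)cc2)occ([Mg]Cl)c1=O | intermediate
12 | racemic chloromagnesium alkoxide of 13 | O=C1C(OC(C)(C)C)=C(OC)C1(O[Mg]Cl)c1coc(-c2ccc(OC(C)(C)C)cc2)c(OC)c1=O | intermediate
13 | racemic 2-tert-butoxy-4-[6-(4-tert-butoxyphenyl)-5-methoxy-4-oxo-4H-pyran-3-yl]-4-hydroxy-3-methoxycyclobut-2-en-1-one | O=C1C(OC(C)(C)C)=C(OC)C1(O)c1coc(-c2ccc(OC(C)(C)C)cc2)c(OC)c1=O | intermediate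
14 | racemic 2-tert-butoxy-4-[6-(4-tert-butoxyphenyl)-5-methoxy-4-oxo-4H-pyran-3-yl]-3,4-dimethoxycyclobut-2-en-1-one | O=C1C(OC(C)(C)C)=C(OC)C1(OC)c1coc(-c2ccc(OC(C)(C)C)cc2)c(OC)c1=O | intermediate
15 | (3Z)-2-tert-butoxy-4-[6-(4-tert-butoxyphenyl)-5-methoxy-4-oxo-4H-pyran-3-yl]-3,4-dimethoxybuta-1,3-dien-1-one | O=C=C(OC(C)(C)C)/C(OC)=C(OC)\c1coc(-c2ccc(OC(C)(C)C)cc2)c(OC)c1=O | intermediate
16 | racemic 7-tert-butoxy-2-(4-tert-butoxyphenyl)-3,5,6-trimethoxy-8aH-chromene-4,8-dione | O=C1C(OC(C)(C)C)=C(OC)C(OC)=C2C(=O)C(OC)=C(c3ccc(OC(C)(C)C)cc3)OC12 | intermediate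
17 | 7-tert-butoxy-2-(4-tert-butoxyphenyl)-8-hydroxy-3,5,6-trimethoxy-4H-chromen-4-one | COc1c(OC(C)(C)C)c(O)c2oc(-c3ccc(OC(C)(C)C)cc3)c(OC)c(=O)c2c1OC | intermediate
18 | 7-tert-butoxy-2-(4-tert-butoxyphenyl)-3,5,6,8-tetramethoxy-4H-chromen-4-one | COc1c(OC(C)(C)C)c(OC)c2oc(-c3ccc(OC(C)(C)C)cc3)c(OC)c(=O)c2c1OC | intermediate
19 | 7-hydroxy-2-(4-hydroxyphenyl)-3,5,6,8-tetramethoxy-4H-chromen-4-one | COc1c(O)c(OC)c2oc(-c3ccc(O)cc3)c(OC)c(=O)c2c1OC | target

## Step count and least certain steps

Total step count: 11. Longest linear sequence: 9 steps (steps 1–4 and 7–11, from 1 to 19); the squarate branch (steps 5 and 6) joins at step 7.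

Step 9 (key step). The closure may be slower than on a plain alkene, because the accepting carbon is the electron-poor C6 of a weakly aromatic pyranone. Longer heating would then be needed, during which the electron-rich para-methoxyphenol can be lost by oxidative demethylation to the 5,8-quinone and the tertiary ethers are stressed. Fallback, from 13 back to 18: alcohol 13 is heated in toluene at 110 °C in the hydroquinone mode of the same ring expansion, which should give 7-tert-butoxy-2-(4-tert-butoxyphenyl)-5,8-dihydroxy-3,6-dimethoxy-4H-chromen-4-one F1. This is oxidised on purpose (air or Ag2O) to 7-tert-butoxy-2-(4-tert-butoxyphenyl)-3,6-dimethoxy-4H-chromene-4,5,8-trione F2. Reductive methylation of F2 (Na2S2O4, then Me2SO4 and K2CO3 in acetone under argon) would place both the O5 and O8 methyl groups and give 18, so that steps 8 and 10 fall away.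

Step 7. Site selectivity between the two squarate carbonyls rests on steric bias alone and may be poor. In addition, the magnesiated pyranone can open by β-elimination if it warms. Fallback, from 6 back to 19, giving up steric control for a symmetric partner: Grignard reagent 11, made from 6 as before, is added to commercial di-tert-butyl squarate to give racemic 2,3-di-tert-butoxy-4-[6-(4-tert-butoxyphenyl)-5-methoxy-4-oxo-4H-pyran-3-yl]-4-hydroxycyclobut-2-en-1-one F3. Ag2O/MeI then gives racemic 2,3-di-tert-butoxy-4-[6-(4-tert-butoxyphenyl)-5-methoxy-4-oxo-4H-pyran-3-yl]-4-methoxycyclobut-2-en-1-one F4, and thermolysis in toluene gives 6,7-di-tert-butoxy-2-(4-tert-butoxyphenyl)-8-hydroxy-3,5-dimethoxy-4H-chromen-4-one F5. MeI/K2CO3 gives 6,7-di-tert-butoxy-2-(4-tert-butoxyphenyl)-3,5,8-trimethoxy-4H-chromen-4-one F6, from which TFA removes all three tert-butyl groups to give 6,7-dihydroxy-2-(4-hydroxyphenyl)-3,5,8-trimethoxy-4H-chromen-4-one F7. Allyl bromide (2 equiv) with K2CO3 should alkylate the two most acidic phenols, para and vinylogously para to the carbonyl, and give 7-(allyloxy)-2-[4-(allyloxy)phenyl]-6-hydroxy-3,5,8-trimethoxy-4H-chromen-4-one F8. MeI/K2CO3 gives 7-(allyloxy)-2-[4-(allyloxy)phenyl]-3,5,6,8-tetramethoxy-4H-chromen-4-one F9, and Pd(PPh3)4 with morpholine removes both allyl groups to give 19.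

Step 4. Iodination may go ortho to the ether on ring B, or the tert-butyl ether may be lost to adventitious acid, instead of clean substitution at pyranone C5. Fallback, from 3 back to 13, installing the C5 halogen before the arene is present: 3 is treated with Br2 in CH2Cl2 at 0 °C and then Et3N (addition–elimination) to give 5-bromo-2-iodo-3-methoxy-4H-pyran-4-one F10. Suzuki coupling with 4 at the more reactive C–I bond gives 5-bromo-2-(4-tert-butoxyphenyl)-3-methoxy-4H-pyran-4-one F11. Bromine–magnesium exchange (iPrMgCl·LiCl, THF, −20 °C) gives 11, which is added to 10 as in step 7 to reach 13.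

Step 6. Elimination of the tert-butyl cation to isobutene may outrun O-alkylation of the weakly nucleophilic anion, leaving free acid and low conversion. Fallback, from 8 back to 10, replacing SN1 alkylation by acyl-type substitution: dried sodium salt 8 is treated with (COCl)2 and catalytic DMF in CH2Cl2 to give 3-chloro-4-methoxycyclobut-3-ene-1,2-dione F12. tBuOH and pyridine in CH2Cl2 at 0 °C then displace chloride by addition–elimination to give 10.

## Further compounds

F1 | step 9 | 7-tert-butoxy-2-(4-tert-butoxyphenyl)-5,8-dihydroxy-3,6-dimethoxy-4H-chromen-4-one | COc1c(OC(C)(C)C)c(O)c2oc(-c3ccc(OC(C)(C)C)cc3)c(OC)c(=O)c2c1O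
F2 | step 9 | 7-tert-butoxy-2-(4-tert-butoxyphenyl)-3,6-dimethoxy-4H-chromene-4,5,8-trione | COC1=C(OC(C)(C)C)C(=O)c2oc(-c3ccc(OC(C)(C)C)cc3)c(OC)c(=O)c2C1=O
F3 | step 7 | racemic 2,3-di-tert-butoxy-4-[6-(4-tert-butoxyphenyl)-5-methoxy-4-oxo-4H-pyran-3-yl]-4-hydroxycyclobut-2-en-1-one | O=C1C(OC(C)(C)C)=C(OC(C)(C)C)C1(O)c1coc(-c2ccc(OC(C)(C)C)cc2)c(OC)c1=O
F4 | step 7 | racemic 2,3-di-tert-butoxy-4-[6-(4-tert-butoxyphenyl)-5-methoxy-4-oxo-4H-pyran-3-yl]-4-methoxycyclobut-2-en-1-one | O=C1C(OC(C)(C)C)=C(OC(C)(C)C)C1(OC)c1coc(-c2ccc(OC(C)(C)C)cc2)c(OC)c1=O
F5 | step 7 | 6,7-di-tert-butoxy-2-(4-tert-butoxyphenyl)-8-hydroxy-3,5-dimethoxy-4H-chromen-4-one | COc1c(-c2ccc(OC(C)(C)C)cc2)oc2c(O)c(OC(C)(C)C)c(OC(C)(C)C)c(OC)c2c1=O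
F6 | step 7 | 6,7-di-tert-butoxy-2-(4-tert-butoxyphenyl)-3,5,8-trimethoxy-4H-chromen-4-one | COc1c(-c2ccc(OC(C)(C)C)cc2)oc2c(OC)c(OC(C)(C)C)c(OC(C)(C)C)c(OC)c2c1=O
F7 | step 7 | 6,7-dihydroxy-2-(4-hydroxyphenyl)-3,5,8-trimethoxy-4H-chromen-4-one | COc1c(-c2ccc(O)cc2)oc2c(OC)c(O)c(O)c(OC)c2c1=O
F8 | step 7 | 7-(allyloxy)-2-[4-(allyloxy)phenyl]-6-hydroxy-3,5,8-trimethoxy-4H-chromen-4-one | COc1c(-c2ccc(OCC=C)cc2)oc2c(OC)c(OCC=C)c(O)c(OC)c2c1=O
F9 | step 7 | 7-(allyloxy)-2-[4-(allyloxy)phenyl]-3,5,6,8-tetramethoxy-4H-chromen-4-one | COc1c(-c2ccc(OCC=C)cc2)oc2c(OC)c(OCC=C)c(OC)c(OC)c2c1=O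
F10 | step 4 | 5-bromo-2-iodo-3-methoxy-4H-pyran-4-one | COc1c(I)occ(Br)c1=O
F11 | step 4 | 5-bromo-2-(4-tert-butoxyphenyl)-3-methoxy-4H-pyran-4-one | COc1c(-c2ccc(OC(C)(C)C)cc2)occ(Br)c1=O
F12 | step 6 | 3-chloro-4-methoxycyclobut-3-ene-1,2-dione | COC1=C(Cl)C(=O)C1=O
A1 | alternative 1 | 7-(benzyloxy)-2-[4-(benzyloxy)phenyl]-3,5,6,8-tetramethoxy-4H-chromen-4-one | COc1c(OCc2ccccc2)c(OC)c2oc(-c3ccc(OCc4ccccc4)cc3)c(OC)c(=O)c2c1OC
A2 | alternative 1 | 7-(benzyloxy)-2-[4-(benzyloxy)phenyl]-6,8-dibromo-3,5-dimethoxy-4H-chromen-4-one | COc1c(-c2ccc(OCc3ccccc3)cc2)oc2c(Br)c(OCc3ccccc3)c(Br)c(OC)c2c1=O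
A3 | alternative 1 | kaempferol (3,5,7-trihydroxy-2-(4-hydroxyphenyl)-4H-chromen-4-one) | O=c1c(O)c(-c2ccc(O)cc2)oc2cc(O)cc(O)c12
A4 | alternative 2 | 6,7-bis(benzyloxy)-2-[4-(benzyloxy)phenyl]-5,8-dimethoxy-4H-chromen-4-one | COc1c(OCc2ccccc2)c(OCc2ccccc2)c(OC)c2c(=O)cc(-c3ccc(OCc4ccccc4)cc3)oc12
A5 | alternative 2 | 3,4-bis(benzyloxy)-2,5-dimethoxy-6-(trimethylsilyl)phenyl trifluoromethanesulfonate | COc1c(OCc2ccccc2)c(OCc2ccccc2)c(OC)c([Si](C)(C)C)c1OS(=O)(=O)C(F)(F)F
A6 | alternative 2 | 3-[4-(benzyloxy)phenyl]prop-2-ynoic acid | OC(=O)C#Cc1ccc(OCc2ccccc2)cc1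
A7 | alternative 3 | 7-(benzyloxy)-2-[4-(benzyloxy)phenyl]-3-iodo-5,6,8-trimethoxy-4H-chromen-4-one | COc1c(OCc2ccccc2)c(OC)c2oc(-c3ccc(OCc4ccccc4)cc3)c(I)c(=O)c2c1OC
A8 | alternative 3 | 1-[4-(benzyloxy)-2,3,5,6-tetramethoxyphenyl]-3-[4-(benzyloxy)phenyl]prop-2-yn-1-one | COc1c(OC)c(C(=O)C#Cc2ccc(OCc3ccccc3)cc2)c(OC)c(OC)c1OCc1ccccc1
A9 | alternative 3 | 3-(benzyloxy)-1,2,4,5-tetramethoxybenzene | COc1cc(OC)c(OC)c(OCc2ccccc2)c1OC
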